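The carbocycle C1–C6 (C1 = C(CH3)OH, C2=C3, C4 = CH carrying the side chain) is read as the methyl adduct of a 4-substituted cyclohex-2-enone, and that enone as a 3-substituted cyclopentanone enolate plus one carbon. Asymmetric conjugate alkenylation of cyclopentenone fixes C4 and delivers the enol ether regiospecifically. Cyclopropanation and Fe(III)-induced cleavage of the shared bond of the resulting 1-siloxybicyclo[3.1.0]hexane (one-carbon ring expansion) insert C2 between C1 and C3 and place the C2=C3 alkene next to C4 in one operation. Methyl addition (C1), Cu-catalysed SN2′ methylation (C7), hydroformylation and α-aminoxylation/Wittig (C9, E-enoate) finish the target.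

Key step: step 3

Atom labels used below: ring C1–C6 as above; side chain C7 (CHCH3), C8, C9 (CHOAc), C10=C11 (C11 carries CO2Me and the 4-methylpent-3-enyl group).

Assumption (chemistry): the ligand and catalyst enantiomers named in steps 1, 6 and 9 are those expected from the usual facial models. Each is available in both forms, so the sense of induction can be chosen freely without changing any other step.

Step 1
Reactants: 1 trimethyl(prop-2-yn-1-yloxy)silane; 2 cyclopent-2-en-1-one
Product: 5 trimethyl{[(2E)-3-[(1S)-3-(trimethylsilyloxy)cyclopent-2-en-1-yl]prop-2-en-1-yl]oxy}silane, via alkenylzirconocene chloride 3 (not isolated), via zirconium enolate 4 (not isolated)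
Conditions: Cp2Zr(H)Cl, THF, rt; then 2, [Rh(cod)(MeCN)2]BF4 (3 mol%), (R)-BINAP (3.3 mol%), rt; then TMSCl, 0 °C
Reagents that add atoms: chlorotrimethylsilane, C[Si](C)(C)Cl
Why: Hydrozirconation gives the (E)-alkenylzirconium reagent, its Rh(I)/BINAP-catalysed asymmetric 1,4-addition (Hayashi-type conjugate addition) selects one enantioface of the enone and so sets C4, and O-silylation of the O-bound zirconium enolate locks the enol double bond between the former carbonyl carbon and the carbon next to C4.

Step 2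
Reactants: 5 trimethyl{[(2E)-3-[(1S)-3-(trimethylsilyloxy)cyclopent-2-en-1-yl]prop-2-en-1-yl]oxy}silane
Product: 6 trimethyl{[(2E)-3-[(1R,4S,5S)-1-(trimethylsilyloxy)bicyclo[3.1.0]hexan-4-yl]prop-2-en-1-yl]oxy}silane
Conditions: Et2Zn, CH2I2, CH2Cl2, 0 °C to rt
Reagents that add atoms: diiodomethane, ICI
Why: In this Furukawa-type Simmons–Smith cyclopropanation the zinc carbenoid reacts fastest with the electron-rich silyl enol ether, so the allylic-ether alkene is spared, and CH2 is delivered anti to the C4 substituent, although both cyclopropane stereocentres are erased in step 3.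

Step 3
Reactants: 6 trimethyl{[(2E)-3-[(1R,4S,5S)-1-(trimethylsilyloxy)bicyclo[3.1.0]hexan-4-yl]prop-2-en-1-yl]oxy}silane
Product: 8 (4S)-4-[(1E)-3-hydroxyprop-1-en-1-yl]cyclohex-2-en-1-one, via chloro ketone 7 (not isolated)
Conditions: FeCl3 (2.2 equiv), DMF, 0 °C to rt; then NaOAc, MeOH, 50 °C
Reagents that add atoms: none
Why: Fe(III) oxidises the siloxycyclopropane with loss of Me3SiCl to an oxygen-centred radical that undergoes β-scission of the internal bicyclo C1–C5 bond, chlorine transfer from FeCl3 traps the ring radical as β-chloro ketone 7, and acetate-mediated E1cB loss of HCl gives the enone; the closest known reaction type is the Ito–Saegusa one-carbon ring expansion of a silyl enol ether through its cyclopropane. No ring is closed: the five-membered ring C1–C3–C4–C5–C6 grows to six because the cyclopropane CH2 (future C2) is inserted between C1 and C3. No new stereocentre is formed; C4 is untouched and carried through, while the two cyclopropane centres become sp2. The step needs cleavage of the internal rather than the external cyclopropane bond and an enone double bond on the C4 side; the first is secured by formation of a secondary ring radical instead of a primary one, the second by the position of the cyclopropane, which the regiospecific enol ether of step 1 fixed. The buffered methanol also methanolyses the primary O–TMS group, so the allylic alcohol is released in the same operation. The weak acetate base is chosen so that the doubly allylic C4–H is not removed.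

Step 4
Reactants: 8 (4S)-4-[(1E)-3-hydroxyprop-1-en-1-yl]cyclohex-2-en-1-one
Product: 9 (1R,4S)-4-[(1E)-3-hydroxyprop-1-en-1-yl]-1-methylcyclohex-2-en-1-ol
Conditions: MeMgBr (2.5 equiv), CeCl3, THF, −78 °C
Reagents that add atoms: methylmagnesium bromide, C[Mg]Br
Why: 1,2-Addition of the weakly basic organocerium reagent to the enone, in which pseudo-axial attack on the half-chair with the C4 substituent pseudo-equatorial should place the methyl group cis to that substituent and the hydroxyl trans to it, setting C1.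

Step 5
Reactants: 9 (1R,4S)-4-[(1E)-3-hydroxyprop-1-en-1-yl]-1-methylcyclohex-2-en-1-ol
Product: 11 (1R,4R)-4-[(1E)-3-bromoprop-1-en-1-yl]-1-methylcyclohex-2-en-1-ol, via allylic mesylate 10 (not isolated)
Conditions: MsCl (1.05 equiv), Et3N, CH2Cl2, −40 °C; then LiBr, THF, 0 °C
Reagents that add atoms: lithium bromide, [Li+].[Br-]
Why: Sulfonylation is selective for the primary allylic hydroxyl over the hindered tertiary one, and SN2 displacement of the mesylate by bromide gives the (E)-allylic bromide (the change of the C4 descriptor is a priority effect only).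

Step 6
Reactants: 11 (1R,4R)-4-[(1E)-3-bromoprop-1-en-1-yl]-1-methylcyclohex-2-en-1-ol
Product: 12 (1R,4R)-4-[(2R)-but-3-en-2-yl]-1-methylcyclohex-2-en-1-ol
Conditions: MeMgBr (2.5 equiv), CuBr·SMe2 (5 mol%), (S,S)-TaniaPhos (6 mol%), CH2Cl2, −75 °C
Reagents that add atoms: methylmagnesium bromide, C[Mg]Br
Why: Copper-catalysed asymmetric allylic alkylation with a Grignard reagent, in which the chiral methylcopper species attacks the γ-carbon (SN2′) so that the ligand decides the face and sets C7, one extra equivalent of MeMgBr being consumed by the tertiary hydroxyl.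

Step 7
Reactants: 12 (1R,4R)-4-[(2R)-but-3-en-2-yl]-1-methylcyclohex-2-en-1-ol
Product: 13 (4R)-4-[(1S,4R)-4-hydroxy-4-methylcyclohex-2-en-1-yl]pentanal
Conditions: CO/H2 (1:1, 10 bar), Rh(acac)(CO)2 (1 mol%), BiPhePhos (3 mol%), toluene, 60 °C
Reagents that add atoms: carbon monoxide, [C-]#[O+]
Why: Rhodium/bisphosphite-catalysed hydroformylation is strongly linear-selective for a monosubstituted alkene with a branched allylic carbon and leaves the hindered 1,2-disubstituted ring alkene untouched.

Step 8
Reactants: 14 5-bromo-2-methylpent-2-ene; 15 methyl (triphenyl-λ5-phosphanylidene)acetate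
Product: 17 methyl 6-methyl-2-(triphenyl-λ5-phosphanylidene)hept-5-enoate, via phosphonium bromide 16 (not isolated)
Conditions: NaI (cat.), MeCN, reflux; then aq. NaOH, CH2Cl2, rt
Reagents that add atoms: none
Why: C-Alkylation of the stabilised ylide by the primary iodide formed in situ (Finkelstein) gives the phosphonium salt, which aqueous base deprotonates to the α-substituted stabilised ylide.

Step 9
Reactants: 13 (4R)-4-[(1S,4R)-4-hydroxy-4-methylcyclohex-2-en-1-yl]pentanal; 17 methyl 6-methyl-2-(triphenyl-λ5-phosphanylidene)hept-5-enoate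
Product: 19 methyl (2E,4S,6R)-4-(anilinooxy)-6-[(1S,4R)-4-hydroxy-4-methylcyclohex-2-en-1-yl]-2-(4-methylpent-3-en-1-yl)hept-2-enoate, via aminoxy aldehyde 18 (not isolated)
Conditions: D-proline (20 mol%), PhNO (1.0 equiv, slow addition), DMSO, rt; then 17, CH2Cl2, 0 °C to rt
Reagents that add atoms: nitrosobenzene, O=Nc1ccccc1
Why: Proline-catalysed α-aminoxylation (enamine O-nitroso aldol) with D-proline sets C9 under catalyst control, and the Wittig reaction of the α-substituted stabilised ylide in the same flask gives the (E)-trisubstituted enoate before the α-oxy aldehyde can epimerise.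

Step 10
Reactants: 19 methyl (2E,4S,6R)-4-(anilinooxy)-6-[(1S,4R)-4-hydroxy-4-methylcyclohex-2-en-1-yl]-2-(4-methylpent-3-en-1-yl)hept-2-enoate
Product: 20 methyl (2E,4S,6R)-4-hydroxy-6-[(1S,4R)-4-hydroxy-4-methylcyclohex-2-en-1-yl]-2-(4-methylpent-3-en-1-yl)hept-2-enoate
Conditions: Cu(OAc)2·H2O (30 mol%), EtOH, rt
Reagents that add atoms: none
Why: Copper(II)-catalysed heterolysis of the weak anilino N–O bond frees the secondary allylic alcohol under neutral conditions that spare the enoate, the acid-sensitive tertiary allylic alcohol and the C9 centre.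

Step 11
Reactants: 20 methyl (2E,4S,6R)-4-hydroxy-6-[(1S,4R)-4-hydroxy-4-methylcyclohex-2-en-1-yl]-2-(4-methylpent-3-en-1-yl)hept-2-enoate
Product: 21 methyl (2E,4S,6R)-4-acetoxy-6-[(1S,4R)-4-hydroxy-4-methylcyclohex-2-en-1-yl]-2-(4-methylpent-3-en-1-yl)hept-2-enoate
Conditions: Ac2O (1.2 equiv), pyridine, DMAP (cat.), CH2Cl2, 0 °C
Reagents that add atoms: acetic anhydride, CC(=O)OC(C)=O
Why: Acylation with acetic anhydride is selective for the secondary hydroxyl because the tertiary allylic hydroxyl reacts far more slowly under these conditions.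

Compound list
1 | trimethyl(prop-2-yn-1-yloxy)silane | C#CCO[Si](C)(C)C | starting material
2 | cyclopent-2-en-1-one | O=C1C=CCC1 | starting material
3 | chlorobis(cyclopentadienyl)[(1E)-3-(trimethylsilyloxy)prop-1-en-1-yl]zirconium | C[Si](C)(C)OC/C=C/[Zr](Cl)(C1C=CC=C1)C1C=CC=C1 | intermediate
4 | chlorobis(cyclopentadienyl)({(3S)-3-[(1E)-3-(trimethylsilyloxy)prop-1-en-1-yl]cyclopent-1-en-1-yl}oxy)zirconium | C[Si](C)(C)OC/C=C/[C@H]1C=C(O[Zr](Cl)(C2C=CC=C2)C2C=CC=C2)CC1 | intermediate
5 | trimethyl{[(2E)-3-[(1S)-3-(trimethylsilyloxy)cyclopent-2-en-1-yl]prop-2-en-1-yl]oxy}silane | C[Si](C)(C)OC/C=C/[C@H]1C=C(O[Si](C)(C)C)CC1 | intermediate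
6 | trimethyl{[(2E)-3-[(1R,4S,5S)-1-(trimethylsilyloxy)bicyclo[3.1.0]hexan-4-yl]prop-2-en-1-yl]oxy}silane | C[Si](C)(C)OC/C=C/[C@H]1[C@@H]2C[C@]2(O[Si](C)(C)C)CC1 | intermediate
7 | (3R,4S)-3-chloro-4-[(1E)-3-(trimethylsilyloxy)prop-1-en-1-yl]cyclohexan-1-one | C[Si](C)(C)OC/C=C/[C@H]1[C@H](Cl)CC(=O)CC1 | intermediate
8 | (4S)-4-[(1E)-3-hydroxyprop-1-en-1-yl]cyclohex-2-en-1-one | OC/C=C/[C@H]1C=CC(=O)CC1 | intermediate
9 | (1R,4S)-4-[(1E)-3-hydroxyprop-1-en-1-yl]-1-methylcyclohex-2-en-1-ol | OC/C=C/[C@H]1C=C[C@](C)(O)CC1 | intermediate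
10 | (2E)-3-[(1S,4R)-4-hydroxy-4-methylcyclohex-2-en-1-yl]prop-2-en-1-yl methanesulfonate | CS(=O)(=O)OC/C=C/[C@H]1C=C[C@](C)(O)CC1 | intermediate
11 | (1R,4R)-4-[(1E)-3-bromoprop-1-en-1-yl]-1-methylcyclohex-2-en-1-ol | BrC/C=C/[C@H]1C=C[C@](C)(O)CC1 | intermediate
12 | (1R,4R)-4-[(2R)-but-3-en-2-yl]-1-methylcyclohex-2-en-1-ol | C=C[C@@H](C)[C@H]1C=C[C@](C)(O)CC1 | intermediate
13 | (4R)-4-[(1S,4R)-4-hydroxy-4-methylcyclohex-2-en-1-yl]pentanal | O=CCC[C@@H](C)[C@H]1C=C[C@](C)(O)CC1 | intermediate
14 | 5-bromo-2-methylpent-2-ene | CC(C)=CCCBr | starting material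
15 | methyl (triphenyl-λ5-phosphanylidene)acetate | COC(=O)C=P(c1ccccc1)(c1ccccc1)c1ccccc1 | starting material
16 | (1-methoxy-6-methyl-1-oxohept-5-en-2-yl)triphenylphosphonium bromide | COC(=O)C(CCC=C(C)C)[P+](c1ccccc1)(c1ccccc1)c1ccccc1.[Br-] | intermediate
17 | methyl 6-methyl-2-(triphenyl-λ5-phosphanylidene)hept-5-enoate | COC(=O)C(CCC=C(C)C)=P(c1ccccc1)(c1ccccc1)c1ccccc1 | intermediate
18 | (2S,4R)-2-(anilinooxy)-4-[(1S,4R)-4-hydroxy-4-methylcyclohex-2-en-1-yl]pentanal | O=C[C@H](C[C@@H](C)[C@H]1C=C[C@](C)(O)CC1)ONc1ccccc1 | intermediate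
19 | methyl (2E,4S,6R)-4-(anilinooxy)-6-[(1S,4R)-4-hydroxy-4-methylcyclohex-2-en-1-yl]-2-(4-methylpent-3-en-1-yl)hept-2-enoate | COC(=O)/C(=C/[C@H](C[C@@H](C)[C@H]1C=C[C@](C)(O)CC1)ONc1ccccc1)CCC=C(C)C | intermediate
20 | methyl (2E,4S,6R)-4-hydroxy-6-[(1S,4R)-4-hydroxy-4-methylcyclohex-2-en-1-yl]-2-(4-methylpent-3-en-1-yl)hept-2-enoate | COC(=O)/C(=C/[C@H](C[C@@H](C)[C@H]1C=C[C@](C)(O)CC1)O)CCC=C(C)C | intermediate
21 | methyl (2E,4S,6R)-4-acetoxy-6-[(1S,4R)-4-hydroxy-4-methylcyclohex-2-en-1-yl]-2-(4-methylpent-3-en-1-yl)hept-2-enoate | COC(=O)/C(=C/[C@H](C[C@@H](C)[C@H]1C=C[C@](C)(O)CC1)OC(C)=O)CCC=C(C)C | target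

Total step count: 11. Longest linear sequence: 10 steps (steps 1–7 and 9–11); step 8 makes the ylide for the convergent step 9.

Steps most likely to fail

Step 3 (key step). The siloxycyclopropane may lose its silyl group before oxidation and then open at the external bond without ring growth. The new enone may also lose the C4 configuration if the doubly allylic C4–H is removed during the elimination. The fallback sets out from 5 and uses a different one-carbon ring expansion. Dibromocarbene (CHBr3, KOt-Bu, pentane, −20 °C) adds to the enol ether, and the adduct opens by electrocyclic cleavage with loss of the silyl bromide to give (4S)-2-bromo-4-[(1E)-3-(trimethylsilyloxy)prop-1-en-1-yl]cyclohex-2-en-1-one F1. Hydrodebromination (Pd(PPh3)4, Bu3SnH, THF) with a methanolic work-up that removes the O–TMS group comes back to the route at 8.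

Step 4. Facial selectivity of the methyl addition may be poor, because pseudo-equatorial attack gives the C1 epimer and a 4-alkenyl group biases the half-chair only weakly. The fallback sets out from 8 and relays the C4 configuration through the neighbouring carbon. Nucleophilic epoxidation (H2O2, NaOH, MeOH, 0 °C) should occur anti to the C4 substituent and give (1S,5S,6S)-5-[(1E)-3-hydroxyprop-1-en-1-yl]-7-oxabicyclo[4.1.0]heptan-2-one F2. MeMgBr (THF, −78 °C) should then add anti to the oxirane to give (1S,2R,5S,6S)-5-[(1E)-3-hydroxyprop-1-en-1-yl]-2-methyl-7-oxabicyclo[4.1.0]heptan-2-ol F3, with the methyl group cis to the side chain. Titanocene(III) deoxygenation of the oxirane (Cp2TiCl2, Zn, THF, rt) restores the C2=C3 alkene and comes back to the route at 9.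

Step 6. The allylic alkylation may lose regiocontrol (SN2 instead of SN2′) at the hindered γ-carbon, or catalyst and substrate induction may be mismatched at C7. The fallback sets out from 9 and uses stereospecific epoxide chemistry instead. Sharpless asymmetric epoxidation (Ti(OiPr)4, D-(−)-DET, TBHP, 4 Å MS, CH2Cl2, −20 °C) of the primary allylic alcohol should give [(2R,3R)-3-[(1R,4R)-4-hydroxy-4-methylcyclohex-2-en-1-yl]oxiran-2-yl]methanol F4. Me3Al (CH2Cl2/hexane, 0 °C) opens it at C7 with inversion to give (2S,3S)-3-[(1R,4R)-4-hydroxy-4-methylcyclohex-2-en-1-yl]butane-1,2-diol F5. Deoxygenative olefination of the vicinal diol (PPh3, I2, imidazole, toluene, 80 °C) comes back to the route at 12.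

Further compounds
F1 | step 3 | (4S)-2-bromo-4-[(1E)-3-(trimethylsilyloxy)prop-1-en-1-yl]cyclohex-2-en-1-one | C[Si](C)(C)OC/C=C/[C@H]1C=C(Br)C(=O)CC1
F2 | step 4 | (1S,5S,6S)-5-[(1E)-3-hydroxyprop-1-en-1-yl]-7-oxabicyclo[4.1.0]heptan-2-one | OC/C=C/[C@H]1[C@@H]2O[C@@H]2C(=O)CC1
F3 | step 4 | (1S,2R,5S,6S)-5-[(1E)-3-hydroxyprop-1-en-1-yl]-2-methyl-7-oxabicyclo[4.1.0]heptan-2-ol | OC/C=C/[C@H]1[C@@H]2O[C@@H]2[C@](C)(O)CC1
F4 | step 6 | [(2R,3R)-3-[(1R,4R)-4-hydroxy-4-methylcyclohex-2-en-1-yl]oxiran-2-yl]methanol | OC[C@H]1O[C@@H]1[C@H]2C=C[C@](C)(O)CC2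
F5 | step 6 | (2S,3S)-3-[(1R,4R)-4-hydroxy-4-methylcyclohex-2-en-1-yl]butane-1,2-diol | OC[C@@H](O)[C@@H](C)[C@H]1C=C[C@](C)(O)CC1
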